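**Plan**

- Retrosynthesis: C13=C14 is cut first (olefination of a methyl ketone), then C4–C5, C9–C10 and C8–O together (one cationic fold), then C2–C3 (Grignard opening of a glycidol) and C1–C2 (hydroxymethylation of an allylic bromide made from geranylacetone).
- Enabling feature: C4 is quaternary and bears the oxygenated carbon C18, and the 8α-oxygen is 1,5-related to C13. An oxirane across C4/C18 can therefore initiate, and the C13 ketone oxygen terminate, a single fold that closes ring A (C1–C5, C10), ring B (C5–C10) and a provisional dihydropyran (O, C8, C9, C11–C13).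
- Forward: the acyclic E,E-epoxy dienone is built linearly; rings A, B and the oxygen ring then form in one step; the enol ether is hydrated back to the 8-hydroxy-13-ketone and the side chain is finished as the E-acid.
- Stereochemistry: C4 comes from (S)-2-methylglycidol (as the (R)-oxirane, inverted on ring closure); C5, C10, C9 and C8 follow from the two E-alkenes in a chair–chair fold; the 13E geometry comes from the Horner–Wadsworth–Emmons step.

Key step: step 9

Assumption: geranylacetone is used as the pure E isomer, and ring compounds carry labdane numbering (C18 = 4α-CH2O, C19 = 4β-CH3, C20 on C10, C17 on C8, C16 on C13).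

**Route**

Step 1
Reactants: 1 (E)-geranylacetone
Product: 2 2-[(3E)-4,8-dimethylnona-3,7-dien-1-yl]-2-methyl-1,3-dioxolane
Conditions: HOCH2CH2OH, p-TsOH (cat.), toluene, reflux (Dean–Stark)
Reagents that add atoms: ethylene glycol, OCCO
Why: Acid-catalysed ketalisation with azeotropic removal of water masks the methyl ketone against the oxidant and the organomagnesium reagents that follow, and no stereocentre is involved.

Step 2
Reactants: 2 2-[(3E)-4,8-dimethylnona-3,7-dien-1-yl]-2-methyl-1,3-dioxolane
Product: 3 (2E,6E)-2,6-dimethyl-9-(2-methyl-1,3-dioxolan-2-yl)nona-2,6-dien-1-ol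
Conditions: SeO2 (cat.), t-BuOOH (in decane), CH2Cl2, 0 °C → rt
Reagents that add atoms: tert-butyl hydroperoxide, CC(C)(C)OO; selenium dioxide (catalytic oxygen carrier), O=[Se]=O
Why: Selenium dioxide allylic oxidation (ene reaction, then [2,3]-sigmatropic shift) should attack the terminal, more electron-rich trisubstituted alkene at its E-methyl group, so the CH2OH (future C1) arrives trans to the chain and fixes the later C1–C10=C5 geometry.

Step 3
Reactants: 3 (2E,6E)-2,6-dimethyl-9-(2-methyl-1,3-dioxolan-2-yl)nona-2,6-dien-1-ol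
Product: 4 2-[(3E,7E)-9-bromo-4,8-dimethylnona-3,7-dien-1-yl]-2-methyl-1,3-dioxolane
Conditions: CBr4, PPh3, CH2Cl2, 0 °C
Reagents that add atoms: carbon tetrabromide, BrC(Br)(Br)Br
Why: The Appel reaction converts the primary allylic alcohol into the bromide by SN2 displacement under non-acidic conditions that spare the ketal and the alkene geometry.

Step 4
Reactants: 4 2-[(3E,7E)-9-bromo-4,8-dimethylnona-3,7-dien-1-yl]-2-methyl-1,3-dioxolane
Product: 6 (3E,7E)-3,7-dimethyl-10-(2-methyl-1,3-dioxolan-2-yl)deca-3,7-dien-1-ol, via alkoxysilane 5 (not isolated)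
Conditions: i-PrOMe2SiCH2MgCl (from i-PrOMe2SiCH2Cl, Mg, THF), CuI (10 mol%), THF, 0 °C; then KF, KHCO3, 30% H2O2, THF/MeOH, rt
Reagents that add atoms: [dimethyl(propan-2-yloxy)silyl]methylmagnesium chloride, CC(C)O[Si](C)(C)C[Mg]Cl; hydrogen peroxide, OO
Why: Copper-catalysed SN2 coupling of the silylmethyl Grignard reagent at the primary allylic carbon followed by Tamao–Fleming oxidation of the C–Si bond is the established nucleophilic hydroxymethylation of allylic halides and should add C2 with the E-alkene retained.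

Step 5
Reactants: 6 (3E,7E)-3,7-dimethyl-10-(2-methyl-1,3-dioxolan-2-yl)deca-3,7-dien-1-ol
Product: 7 2-[(3E,7E)-10-bromo-4,8-dimethyldeca-3,7-dien-1-yl]-2-methyl-1,3-dioxolane
Conditions: CBr4, PPh3, CH2Cl2, 0 °C
Reagents that add atoms: carbon tetrabromide, BrC(Br)(Br)Br
Why: A second Appel reaction gives the primary homoallylic bromide needed for Grignard formation, again without acid.

Step 6
Reactants: 7 2-[(3E,7E)-10-bromo-4,8-dimethyldeca-3,7-dien-1-yl]-2-methyl-1,3-dioxolane; 8 (S)-2-methylglycidol
Product: 11 (2R,6E,10E)-2,6,10-trimethyl-13-(2-methyl-1,3-dioxolan-2-yl)trideca-6,10-diene-1,2-diol, via Grignard reagent 9 (not isolated), via magnesium alkoxide 10 (not isolated)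
Conditions: 7, Mg, THF, rt; 8, i-PrMgCl (1.0 equiv), THF, −40 °C; combine, CuI (10 mol%), −40 → 0 °C; aq. NH4Cl
Reagents that add atoms: none
Why: In this copper-catalysed Grignard opening of an epoxide the organocopper species should attack only the unhindered CH2 terminus of the oxirane, whose hydroxyl is masked as its magnesium alkoxide, so the C2–C3 bond forms without touching the quaternary centre, which is carried over intact from 8 as the (R)-tertiary carbinol.

Step 7
Reactants: 11 (2R,6E,10E)-2,6,10-trimethyl-13-(2-methyl-1,3-dioxolan-2-yl)trideca-6,10-diene-1,2-diol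
Product: 12 (5E,9E,14R)-14,15-dihydroxy-6,10,14-trimethylpentadeca-5,9-dien-2-one
Conditions: PPTS, acetone/H2O, 50 °C
Reagents that add atoms: water, O
Why: Mild acid-catalysed ketal hydrolysis frees the methyl ketone before the acid-sensitive oxirane exists, and the diol and both alkenes should be inert to it.

Step 8
Reactants: 12 (5E,9E,14R)-14,15-dihydroxy-6,10,14-trimethylpentadeca-5,9-dien-2-one
Product: 14 (5E,9E)-6,10-dimethyl-13-[(2R)-2-methyloxiran-2-yl]trideca-5,9-dien-2-one, via primary tosylate 13 (not isolated)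
Conditions: TsCl, Et3N, DMAP (cat.), CH2Cl2, 0 °C; then K2CO3, MeOH, rt
Reagents that add atoms: none
Why: Selective sulfonylation of the primary hydroxyl and intramolecular Williamson closure by the tertiary alkoxide give the 2,2-disubstituted oxirane without ever breaking the C4–O bond, so the configuration from step 6 is retained.

Step 9
Reactants: 14 (5E,9E)-6,10-dimethyl-13-[(2R)-2-methyloxiran-2-yl]trideca-5,9-dien-2-one
Product: 15 18-hydroxy-8α,13-epoxy-14,15-dinorlabd-12-ene (5α-H, 9α-H, 10β-CH3, 4α-CH2OH)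
Conditions: MeAlCl2 (2.5 equiv), CH2Cl2, −78 °C; Et3N, then aq. NaHCO3
Reagents that add atoms: none
Why: This is an epoxide-initiated cationic polyene cyclisation (closest known type: Lewis-acid epoxy-polyene cyclisation, with the ketone-oxygen termination known from acid cyclisation of farnesylacetone-type dienones): MeAlCl2 binds the oxirane oxygen, C5 of the C5=C10 alkene attacks tertiary C4 anti to the breaking C4–O bond, C9 of the C8=C9 alkene takes the C10 cation, the C13 carbonyl oxygen takes the C8 cation, and the oxocarbenium ion loses H-12 to give the enol ether. Ring A (C4–C5) closes 6-endo-trig at the alkene with exo opening of the oxirane, ring B (C9–C10) closes 6-endo-trig, and the oxygen ring (C8–O) closes as a six-membered oxocarbenium ion containing both atoms of the carbonyl. C4 is set by inversion of the (R)-oxirane carbon, C5 and C10 by anti addition across the E C5=C10 bond, and C9 and C8 by anti addition across the E C8=C9 bond in a chair–chair fold, which gives the trans ring fusion, the equatorial 9β chain and the equatorial 8α oxygen. The step needs alkene capture at C4 to outrun 1,2-hydride shift from C18, which the low temperature, the aprotic alkylaluminium Lewis acid and six-membered participation by a nucleophilic trisubstituted alkene are meant to secure, and it needs oxygen rather than carbon termination, which the non-enolised ketone secures. It also needs the chair in which the oxirane CH2, still bonded to the aluminium-bound oxygen, is equatorial and C19 axial, since the other chair would give the axial-CH2OH diastereomer with the mirror-image ring fusion; the bulk of the CH2–O–Al arm at the site next to C20 is relied on for this, and because the one oxirane centre is the only source of absolute configuration this partition is the first point to verify.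

Step 10
Reactants: 15 18-hydroxy-8α,13-epoxy-14,15-dinorlabd-12-ene
Product: 16 18-acetoxy-8α,13-epoxy-14,15-dinorlabd-12-ene
Conditions: Ac2O, pyridine, DMAP (cat.), CH2Cl2, 0 °C → rt
Reagents that add atoms: acetic anhydride, CC(=O)OC(C)=O
Why: DMAP-catalysed acylation of the primary alcohol under basic conditions leaves the acid-labile enol ether untouched, and the 8-oxygen is still tied up in the ring so no selectivity question arises.

Step 11
Reactants: 16 18-acetoxy-8α,13-epoxy-14,15-dinorlabd-12-ene
Product: 17 18-acetoxy-8α-hydroxy-14,15-dinorlabdan-13-one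
Conditions: 0.5 M aq. HCl, THF, 0 °C → rt
Reagents that add atoms: water, O
Why: Acid-catalysed hydration of the cyclic enol ether (protonation at C12, water addition at C13, opening of the hemiketal) unveils the 8α-tertiary alcohol and the C13 methyl ketone without breaking C8–O, so C8 keeps its configuration, the acetate should survive the dilute acid, and any exocyclic enol ether isomer converges on the same ketone.

Step 12
Reactants: 17 18-acetoxy-8α-hydroxy-14,15-dinorlabdan-13-one
Product: 18 allyl (13E)-18-acetoxy-8α-hydroxylabd-13-en-15-oate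
Conditions: (EtO)2P(O)CH2CO2CH2CH=CH2, NaH (slight deficit to the phosphonate), THF, 0 → 45 °C
Reagents that add atoms: allyl diethylphosphonoacetate, CCOP(=O)(OCC)CC(=O)OCC=C
Why: Horner–Wadsworth–Emmons olefination of the methyl ketone with the stabilised phosphonate anion should favour the E-enoate through reversible addition (the Z isomer to be removed by chromatography), and the weakly basic anion should leave the acetate and the tertiary alcohol alone.

Step 13
Reactants: 18 allyl (13E)-18-acetoxy-8α-hydroxylabd-13-en-15-oate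
Product: 19 (13E)-18-acetoxy-8α-hydroxylabd-13-en-15-oic acid
Conditions: Pd(PPh3)4 (5 mol%), morpholine, THF, rt; dilute acid work-up
Reagents that add atoms: none
Why: Tsuji–Trost-type Pd(0) deallylation with morpholine as allyl acceptor frees the acid under neutral conditions that keep the primary acetate, the tertiary alcohol and the E-enoate.

**Compound list**

1 | (E)-geranylacetone, (5E)-6,10-dimethylundeca-5,9-dien-2-one | CC(C)=CCC/C(C)=C/CCC(C)=O | starting material
2 | 2-[(3E)-4,8-dimethylnona-3,7-dien-1-yl]-2-methyl-1,3-dioxolane | CC(C)=CCC/C(C)=C/CCC1(C)OCCO1 | intermediate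
3 | (2E,6E)-2,6-dimethyl-9-(2-methyl-1,3-dioxolan-2-yl)nona-2,6-dien-1-ol | OC/C(C)=C/CC/C(C)=C/CCC1(C)OCCO1 | intermediate
4 | 2-[(3E,7E)-9-bromo-4,8-dimethylnona-3,7-dien-1-yl]-2-methyl-1,3-dioxolane | BrC/C(C)=C/CC/C(C)=C/CCC1(C)OCCO1 | intermediate
5 | 2-[(3E,7E)-10-[dimethyl(propan-2-yloxy)silyl]-4,8-dimethyldeca-3,7-dien-1-yl]-2-methyl-1,3-dioxolane | CC(C)O[Si](C)(C)CC/C(C)=C/CC/C(C)=C/CCC1(C)OCCO1 | intermediate
6 | (3E,7E)-3,7-dimethyl-10-(2-methyl-1,3-dioxolan-2-yl)deca-3,7-dien-1-ol | OCC/C(C)=C/CC/C(C)=C/CCC1(C)OCCO1 | intermediate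
7 | 2-[(3E,7E)-10-bromo-4,8-dimethyldeca-3,7-dien-1-yl]-2-methyl-1,3-dioxolane | BrCC/C(C)=C/CC/C(C)=C/CCC1(C)OCCO1 | intermediate
8 | (S)-2-methylglycidol, [(2S)-2-methyloxiran-2-yl]methanol | C1O[C@@]1(C)CO | starting material
9 | [(3E,7E)-3,7-dimethyl-10-(2-methyl-1,3-dioxolan-2-yl)deca-3,7-dien-1-yl]magnesium bromide | Br[Mg]CC/C(C)=C/CC/C(C)=C/CCC1(C)OCCO1 | intermediate
10 | chloromagnesium alkoxide of (S)-2-methylglycidol | C1O[C@@]1(C)CO[Mg]Cl | intermediate
11 | (2R,6E,10E)-2,6,10-trimethyl-13-(2-methyl-1,3-dioxolan-2-yl)trideca-6,10-diene-1,2-diol | OC[C@](C)(O)CCC/C(C)=C/CC/C(C)=C/CCC1(C)OCCO1 | intermediate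
12 | (5E,9E,14R)-14,15-dihydroxy-6,10,14-trimethylpentadeca-5,9-dien-2-one | OC[C@](C)(O)CCC/C(C)=C/CC/C(C)=C/CCC(C)=O | intermediate
13 | (2R,6E,10E)-2-hydroxy-2,6,10-trimethyl-14-oxopentadeca-6,10-dien-1-yl 4-methylbenzenesulfonate | Cc1ccc(cc1)S(=O)(=O)OC[C@](C)(O)CCC/C(C)=C/CC/C(C)=C/CCC(C)=O | intermediate
14 | (5E,9E)-6,10-dimethyl-13-[(2R)-2-methyloxiran-2-yl]trideca-5,9-dien-2-one | C1O[C@]1(C)CCC/C(C)=C/CC/C(C)=C/CCC(C)=O | intermediate
15 | 18-hydroxy-8α,13-epoxy-14,15-dinorlabd-12-ene | OC[C@]1(C)CCC[C@]2(C)[C@H]3CC=C(C)O[C@]3(C)CC[C@@H]12 | intermediate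
16 | 18-acetoxy-8α,13-epoxy-14,15-dinorlabd-12-ene | CC(=O)OC[C@]1(C)CCC[C@]2(C)[C@H]3CC=C(C)O[C@]3(C)CC[C@@H]12 | intermediate
17 | 18-acetoxy-8α-hydroxy-14,15-dinorlabdan-13-one | CC(=O)OC[C@]1(C)CCC[C@]2(C)[C@@H](CCC(C)=O)[C@](C)(O)CC[C@@H]12 | intermediate
18 | allyl (13E)-18-acetoxy-8α-hydroxylabd-13-en-15-oate | CC(=O)OC[C@]1(C)CCC[C@]2(C)[C@@H](CC/C(C)=C/C(=O)OCC=C)[C@](C)(O)CC[C@@H]12 | intermediate
19 | (13E)-18-acetoxy-8α-hydroxylabd-13-en-15-oic acid | CC(=O)OC[C@]1(C)CCC[C@]2(C)[C@@H](CC/C(C)=C/C(=O)O)[C@](C)(O)CC[C@@H]12 | target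

**Step count and risks**

Total step count: 13. Longest linear sequence: 13 steps, from 1 to 19; 8 enters at step 6.

Steps most likely to fail:

1. Step 9. Two processes could drain material: 1,2-hydride shift in the opened oxirane could outrun alkene capture, or the chain could fold through the chair that places the oxirane methylene axial. The second cannot be repaired afterwards because C4 is quaternary; since that methylene is tied back by its oxygen while the methyl is not, this partition is genuinely uncertain. The fallback changes the initiator to a trisubstituted C3–C4 oxirane, whose alkene geometry rather than a chair preference fixes C4, at the price of removing a 3-hydroxyl. It sets out from bromide 7 (as Grignard reagent 9) and returns at 15. Formylation of 9 with DMF would give (4E,8E)-4,8-dimethyl-11-(2-methyl-1,3-dioxolan-2-yl)undeca-4,8-dienal F1. Wittig reaction with ethyl 2-(triphenylphosphoranylidene)propanoate would give ethyl (2E,6E,10E)-2,6,10-trimethyl-13-(2-methyl-1,3-dioxolan-2-yl)trideca-2,6,10-trienoate F2. DIBAL-H would give (2E,6E,10E)-2,6,10-trimethyl-13-(2-methyl-1,3-dioxolan-2-yl)trideca-2,6,10-trien-1-ol F3, and PPTS in wet acetone would give (5E,9E,13E)-15-hydroxy-6,10,14-trimethylpentadeca-5,9,13-trien-2-one F4. Sharpless asymmetric epoxidation with L-(+)-diethyl tartrate would give (5E,9E)-12-[(2S,3S)-3-(hydroxymethyl)-3-methyloxiran-2-yl]-6,10-dimethyldodeca-5,9-dien-2-one F5, and TBDPSCl/imidazole its tert-butyldiphenylsilyl ether F6. MeAlCl2 at −78 °C should fold F6 as in step 9 to 18-(tert-butyldiphenylsilyloxy)-8α,13-epoxy-14,15-dinorlabd-12-en-3β-ol F7, the E-CH2OSi group of the oxirane becoming the equatorial C18 by the geometry of the opening. Barton–McCombie deoxygenation through the 3-O-(methylsulfanyl)thiocarbonyl derivative F8 (NaH, CS2, MeI; then Bu3SnH, AIBN) would give 18-(tert-butyldiphenylsilyloxy)-8α,13-epoxy-14,15-dinorlabd-12-ene F9, and TBAF would then give 15.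

2. Step 6. Magnesium insertion into the homoallylic bromide may be incomplete or accompanied by Wurtz coupling, and magnesium halide may open the oxirane to a halohydrin, all of which waste the advanced fragment. The fallback replaces the organomagnesium nucleophile by a sulfone-stabilised carbanion; it sets out from 7 and returns at 11. Sodium benzenesulfinate in DMF would give 2-[(3E,7E)-10-(benzenesulfonyl)-4,8-dimethyldeca-3,7-dien-1-yl]-2-methyl-1,3-dioxolane F10. n-BuLi would give its α-lithio derivative F11, which in THF/DMPU should open alkoxide 10 at the CH2 terminus to give (2R,6E,10E)-4-(benzenesulfonyl)-2,6,10-trimethyl-13-(2-methyl-1,3-dioxolan-2-yl)trideca-6,10-diene-1,2-diol F12 as a mixture of epimers at the sulfonyl carbon. Sodium amalgam in buffered methanol would remove the sulfonyl group to give 11.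

3. Step 12. Olefination of the ketone, which is partly masked as its cyclic hemiketal, may be slow; the E/Z preference may erode; and the 8-alkoxide may add in conjugate fashion to the new enoate. The fallback builds the enoic acid by metathesis under neutral conditions; it sets out from 17 and returns at 19. Wittig methylenation (Ph3P=CH2, THF, 0 °C) would give 18-acetoxy-14,15-dinorlabd-13(16)-en-8α-ol F13, and cross-metathesis of F13 with acrylic acid (Hoveyda–Grubbs second-generation catalyst, CH2Cl2, 40 °C) should give 19 directly under thermodynamic E control.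

**Further compounds**

F1 | step 9 | (4E,8E)-4,8-dimethyl-11-(2-methyl-1,3-dioxolan-2-yl)undeca-4,8-dienal | O=CCC/C(C)=C/CC/C(C)=C/CCC1(C)OCCO1
F2 | step 9 | ethyl (2E,6E,10E)-2,6,10-trimethyl-13-(2-methyl-1,3-dioxolan-2-yl)trideca-2,6,10-trienoate | CCOC(=O)/C(C)=C/CC/C(C)=C/CC/C(C)=C/CCC1(C)OCCO1
F3 | step 9 | (2E,6E,10E)-2,6,10-trimethyl-13-(2-methyl-1,3-dioxolan-2-yl)trideca-2,6,10-trien-1-ol | OC/C(C)=C/CC/C(C)=C/CC/C(C)=C/CCC1(C)OCCO1
F4 | step 9 | (5E,9E,13E)-15-hydroxy-6,10,14-trimethylpentadeca-5,9,13-trien-2-one | OC/C(C)=C/CC/C(C)=C/CC/C(C)=C/CCC(C)=O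
F5 | step 9 | (5E,9E)-12-[(2S,3S)-3-(hydroxymethyl)-3-methyloxiran-2-yl]-6,10-dimethyldodeca-5,9-dien-2-one | OC[C@]1(C)O[C@H]1CC/C(C)=C/CC/C(C)=C/CCC(C)=O
F6 | step 9 | (5E,9E)-12-[(2S,3S)-3-[(tert-butyldiphenylsilyl)oxymethyl]-3-methyloxiran-2-yl]-6,10-dimethyldodeca-5,9-dien-2-one | CC(C)(C)[Si](OC[C@]1(C)O[C@H]1CC/C(C)=C/CC/C(C)=C/CCC(C)=O)(c1ccccc1)c1ccccc1
F7 | step 9 | 18-(tert-butyldiphenylsilyloxy)-8α,13-epoxy-14,15-dinorlabd-12-en-3β-ol | CC(C)(C)[Si](OC[C@]1(C)[C@@H](O)CC[C@]2(C)[C@H]3CC=C(C)O[C@]3(C)CC[C@@H]12)(c1ccccc1)c1ccccc1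
F8 | step 9 | O-[18-(tert-butyldiphenylsilyloxy)-8α,13-epoxy-14,15-dinorlabd-12-en-3β-yl] S-methyl carbonodithioate | CC(C)(C)[Si](OC[C@]1(C)[C@@H](OC(=S)SC)CC[C@]2(C)[C@H]3CC=C(C)O[C@]3(C)CC[C@@H]12)(c1ccccc1)c1ccccc1
F9 | step 9 | 18-(tert-butyldiphenylsilyloxy)-8α,13-epoxy-14,15-dinorlabd-12-ene | CC(C)(C)[Si](OC[C@]1(C)CCC[C@]2(C)[C@H]3CC=C(C)O[C@]3(C)CC[C@@H]12)(c1ccccc1)c1ccccc1
F10 | step 6 | 2-[(3E,7E)-10-(benzenesulfonyl)-4,8-dimethyldeca-3,7-dien-1-yl]-2-methyl-1,3-dioxolane | O=S(=O)(CC/C(C)=C/CC/C(C)=C/CCC1(C)OCCO1)c1ccccc1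
F11 | step 6 | α-lithio derivative of sulfone F10 | [Li]C(C/C(C)=C/CC/C(C)=C/CCC1(C)OCCO1)S(=O)(=O)c1ccccc1
F12 | step 6 | (2R,6E,10E)-4-(benzenesulfonyl)-2,6,10-trimethyl-13-(2-methyl-1,3-dioxolan-2-yl)trideca-6,10-diene-1,2-diol (C4 epimers) | OC[C@](C)(O)CC(C/C(C)=C/CC/C(C)=C/CCC1(C)OCCO1)S(=O)(=O)c1ccccc1
F13 | step 12 | 18-acetoxy-14,15-dinorlabd-13(16)-en-8α-ol | CC(=O)OC[C@]1(C)CCC[C@]2(C)[C@@H](CCC(C)=C)[C@](C)(O)CC[C@@H]12
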